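## Retrosynthetic overview
1. Anabsin ⇒ absinthin. The last ring (oxolane C10'–O–C4') and the C3'-OH come from one exo, syn oxidative cyclisation of C10'-OH onto C3'=C4'.
2. Absinthin ⇒ 2 × artabsin. The norbornene core forms by spontaneous dimerisation of the cyclopentadiene through its 2,4-diene tautomer.
3. Artabsin ⇒ 10β-hydroxy-3-oxoguai-4-en-12,6-olide ⇒ key step. This is a 6/6 → 5/7 skeletal 1,2-shift of a 10-epi-eudesma-1,4-dien-3-one: C5 moves from C10 to C1 and water enters C10 with inversion.
4. Dienone ⇒ cross-conjugated trienone + propionate (C7–C11 by 1,6-addition, C6–O by γ-oxidation). Trienone ⇒ octalone ⇒ 2-methylcyclohexanone + ethyl vinyl ketone, with C10 set by a chiral-imine Michael addition.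
5. Ring order: B (bought) → A (annulation) → A/B reshaped to cyclopentene/cycloheptane plus lactone → norbornene → oxolane.

Assumption: names use eudesmane/guaiane numbering (C1–C15; primed atoms are the diene-derived half of the dimer), and (S)-1-phenylethylamine is a recovered chiral auxiliary, not a starting material.

## Route

Step 1
Reactants: 1 2-methylcyclohexan-1-one (racemic); 2 pent-1-en-3-one
Product: 5 (R)-2-methyl-2-(3-oxopentyl)cyclohexan-1-one, via ketimine 3 (not isolated), via Michael adduct imine 4 (not isolated)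
Conditions: (S)-PhCH(CH3)NH2, TsOH (cat.), PhMe, reflux (−H2O); 2, THF, 25 °C, 72 h; 20% aq AcOH, 25 °C
Reagents that add atoms: water, O; (S)-1-phenylethylamine, C[C@H](N)c1ccccc1 (its atoms sit only in 3 and 4)
Why: d'Angelo asymmetric Michael addition: the more substituted secondary-enamine tautomer of chiral imine 3 adds to 2 on the face away from the phenyl group, which deracemises 1 and sets the quaternary C10 as R (about 90–95% ee, upgraded later because heterochiral dimers are separable diastereomers).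

Step 2
Reactants: 5 (R)-2-methyl-2-(3-oxopentyl)cyclohexan-1-one
Product: 6 (4aR)-1,4a-dimethyl-4,4a,5,6,7,8-hexahydronaphthalen-2(3H)-one
Conditions: NaOMe, MeOH, 60 °C
Reagents that add atoms: none
Why: Intramolecular aldol condensation (second half of a Robinson annulation) closes ring A, and the quaternary centre cannot epimerise.

Step 3
Reactants: 6 (4aR)-1,4a-dimethyl-4,4a,5,6,7,8-hexahydronaphthalen-2(3H)-one
Product: 7 (4aR)-1,4a-dimethyl-5,6-dihydronaphthalen-2(4aH)-one (1,4,6-trien-3-one in eudesmane numbering)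
Conditions: DDQ (2.6 equiv), TsOH·H2O (10 mol %), 1,4-dioxane, 100 °C
Reagents that add atoms: none
Why: DDQ dehydrogenation (hydride abstraction from the acid-formed 3,5-dienol, then from the 2,4-dienol) gives the 1,4,6-trien-3-one as it does for steroidal 4-en-3-ones, and no stereocentre is touched.

Step 4
Reactants: 8 methyl propanoate
Product: 9 (E)-1-methoxy-1-(trimethylsilyloxy)prop-1-ene
Conditions: LDA, THF, −78 °C; TMSCl, −78 → 25 °C; distil
Reagents that add atoms: chlorotrimethylsilane, C[Si](C)(C)Cl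
Why: Kinetic Ireland-type deprotonation gives the E(O)-enolate and O-silylation gives the (E)-ketene silyl acetal, with no stereocentre formed.

Step 5
Reactants: 7 (4aR)-1,4a-dimethyl-5,6-dihydronaphthalen-2(4aH)-one; 9 (E)-1-methoxy-1-(trimethylsilyloxy)prop-1-ene
Product: 11 methyl (6S,7S,10R,11S)-6-hydroxy-3-oxoeudesma-1,4-dien-12-oate (6α-OH 7β-side chain 10α-CH3), via silyl trienol ether 10 (not isolated)
Conditions: 9 (1.5 equiv), Tf2NH (2 mol %), CH2Cl2, −78 °C; NaHCO3, mCPBA, −40 → 0 °C; aq citric acid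
Reagents that add atoms: 3-chloroperoxybenzoic acid, OOC(=O)c1cccc(Cl)c1
Why: Vinylogous (1,6) Mukaiyama–Michael addition followed by vinylogous Rubottom oxidation: the branched nucleophile avoids the neopentyl C1 and attacks C7 axially, anti to the C10 methyl (the 7α rule of steroidal dienones), a synclinal open transition state with the nucleophile's H over ring B sets C11 as S (minor epimer removed by chromatography), and the peracid then attacks C6 of 10 axially and trans to the new side chain (the 6β rule of steroidal dienol ethers), giving a trans-diaxial 6α-OH/7β-chain pair that cannot lactonise yet.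

Step 6
Reactants: 11 methyl (6S,7S,10R,11S)-6-hydroxy-3-oxoeudesma-1,4-dien-12-oate
Product: 13 (1S,6S,7S,10S,11S)-10-hydroxy-3-oxoguai-4-en-12,6-olide (1βH 10β-OH; 1,10-di-epi-isophotosantonic lactone), via guaiane dihydroxy ester 12 (not isolated)
Conditions: hν (medium-pressure Hg, Pyrex), AcOH–H2O 1:1, 20 °C; then dark, 80 °C, 2 h
Reagents that add atoms: water, O
Why: Key skeletal rearrangement (cross-conjugated dienone to hydroazulenone, the santonin to isophotosantonic lactone type, a stepwise process): excited-state C1–C5 bonding gives a cyclopropyl zwitterion, protonation makes a cyclopropylcarbinyl cation, and water opens the C5–C10 bond from the rear, so C5 has shifted from C10 to C1 (ring A 6→5, ring B 6→7), the R quaternary C10 is converted with inversion into the 10β (S) carbinol, H-1 ends β, and the now flexible 6α-OH/ester pair lactonises on warming without touching C6, C7 or C11.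

Step 7
Reactants: 13 (1S,6S,7S,10S,11S)-10-hydroxy-3-oxoguai-4-en-12,6-olide
Product: 14 (1S,3R,6S,7S,10S,11S)-3,10-dihydroxyguai-4-en-12,6-olide (3α-OH)
Conditions: NaBH4, CeCl3·7H2O, MeOH, −20 °C
Reagents that add atoms: none
Why: Luche 1,2-reduction in which hydride enters from the β face, away from C10 and its α-methyl, to give the 3α-alcohol (a stereocentre removed in the next step), while lactone and tertiary alcohol are inert.

Step 8
Reactants: 14 (1S,3R,6S,7S,10S,11S)-3,10-dihydroxyguai-4-en-12,6-olide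
Product: 17 artabsin [(6S,7S,10S,11S)-10-hydroxyguaia-1(5),3-dien-12,6-olide], via allylic mesylate 15 (not isolated), via 1βH-2,4-diene 16 (not isolated)
Conditions: MsCl (1.05 equiv), Et3N, CH2Cl2, −30 → 0 °C; then PhMe (5 mM), 45 °C, 4 h
Reagents that add atoms: methanesulfonyl chloride, CS(=O)(=O)Cl (its atoms sit only in 15)
Why: Selective mesylation of the secondary allylic alcohol and amine-induced 1,2-elimination give 2,4-diene 16, and fast 1,5-hydrogen shifts of the cyclopentadiene funnel it in dilute solution to the most substituted diene 17, which erases the unwanted 1β-H.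

Step 9
Reactants: 17 artabsin (2 molecules)
Product: 19 absinthin, via 1αH-2,4-diene 18 (not isolated)
Conditions: neat film, Ar, dark, 25 °C, 10 d
Reagents that add atoms: none
Why: Biomimetic Diels–Alder dimerisation: 17 equilibrates by 1,5-H shift with 2,4-diene 18 (1α-H), one molecule reacts as diene (C2'/C5') and one as dienophile (C2=C3), each on its α face anti to the C10 branch and in the endo mode, which sets C1, C2, C3, C1', C2' and C5' and places C10'-OH syn over C3'=C4'.

Step 10
Reactants: 19 absinthin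
Product: 22 anabsin, via perrhenate ester 20 (not isolated), via rhenium(V) alkoxide 21 (not isolated)
Conditions: Re2O7 (1.5 equiv), 2,6-lutidine (3 equiv), CH2Cl2, −40 → 0 °C; H2O
Reagents that add atoms: rhenium(VII) oxide, O=[Re](=O)(=O)O[Re](=O)(=O)=O
Why: Proposed new method: perrhenate-ester syn-oxidative cyclisation on a strained bridged alkene; the tertiary C10'-OH, which absinthin holds directly over the exo face of the norbornene C3'=C4' bond, forms perrhenate ester 20, whose RO–Re=O unit adds across the alkene from that one face so that the ether oxygen binds the more substituted C4' (5-exo) and an oxo oxygen binds C3', both exo and cis, and hydrolysis of rhenium(V) alkoxide 21 frees the 3'-OH; the other tertiary alcohol could reach the hindered C4=C5 bond only in a 4-exo/5-endo sense and stays out, and lutidine buffers HReO4 against ionisation of the tertiary esters; the closest known reaction type is the Re(VII) (Kennedy-type) syn-oxidative cyclisation of flexible acyclic bishomoallylic alcohols to 2-(1-hydroxyalkyl)tetrahydrofurans, which has not been shown on a bicyclic alkene or for closing a cage ether.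

## Compound list
1 | 2-methylcyclohexan-1-one (racemic) | CC1CCCCC1=O | starting material
2 | pent-1-en-3-one | CCC(=O)C=C | starting material
3 | N-[(S)-1-phenylethyl] ketimine of 1 | CC1CCCCC1=N[C@@H](C)c1ccccc1 | intermediate (not isolated)
4 | Michael adduct imine | CCC(=O)CC[C@@]1(C)CCCCC1=N[C@@H](C)c1ccccc1 | intermediate (not isolated)
5 | (R)-2-methyl-2-(3-oxopentyl)cyclohexan-1-one | CCC(=O)CC[C@@]1(C)CCCCC1=O | intermediate
6 | (4aR)-1,4a-dimethyl-4,4a,5,6,7,8-hexahydronaphthalen-2(3H)-one | CC1=C2CCCC[C@]2(C)CCC1=O | intermediate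
7 | (4aR)-1,4a-dimethyl-5,6-dihydronaphthalen-2(4aH)-one | CC1=C2C=CCC[C@]2(C)C=CC1=O | intermediate
8 | methyl propanoate | CCC(=O)OC | starting material
9 | (E)-1-methoxy-1-(trimethylsilyloxy)prop-1-ene | C/C=C(\OC)O[Si](C)(C)C | intermediate
10 | methyl (7R,10R,11S)-3-(trimethylsilyloxy)eudesma-1,3,5-trien-12-oate | CC1=C(O[Si](C)(C)C)C=C[C@@]2(C)CC[C@@H]([C@H](C)C(=O)OC)C=C12 | intermediate (not isolated)
11 | methyl (6S,7S,10R,11S)-6-hydroxy-3-oxoeudesma-1,4-dien-12-oate | CC1=C2[C@@H](O)[C@@H](CC[C@]2(C)C=CC1=O)[C@H](C)C(=O)OC | intermediate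
12 | methyl (1S,6S,7S,10S,11S)-6,10-dihydroxy-3-oxoguai-4-en-12-oate | CC1=C2[C@@H](O)[C@@H](CC[C@](C)(O)[C@H]2CC1=O)[C@H](C)C(=O)OC | intermediate (not isolated)
13 | (1S,6S,7S,10S,11S)-10-hydroxy-3-oxoguai-4-en-12,6-olide | CC1=C2[C@H]3OC(=O)[C@@H](C)[C@@H]3CC[C@](C)(O)[C@H]2CC1=O | intermediate
14 | (1S,3R,6S,7S,10S,11S)-3,10-dihydroxyguai-4-en-12,6-olide | CC1=C2[C@H]3OC(=O)[C@@H](C)[C@@H]3CC[C@](C)(O)[C@H]2C[C@H]1O | intermediate
15 | 3-O-methanesulfonate of 14 | CC1=C2[C@H]3OC(=O)[C@@H](C)[C@@H]3CC[C@](C)(O)[C@H]2C[C@H]1OS(C)(=O)=O | intermediate (not isolated)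
16 | (1S,6S,7S,10S,11S)-10-hydroxyguaia-2,4-dien-12,6-olide (1βH) | CC1=C2[C@H]3OC(=O)[C@@H](C)[C@@H]3CC[C@](C)(O)[C@H]2C=C1 | intermediate (not isolated)
17 | artabsin | CC1=CCC2=C1[C@H]3OC(=O)[C@@H](C)[C@@H]3CC[C@]2(C)O | intermediate
18 | (1R,6S,7S,10S,11S)-10-hydroxyguaia-2,4-dien-12,6-olide (1αH) | CC1=C2[C@H]3OC(=O)[C@@H](C)[C@@H]3CC[C@](C)(O)[C@@H]2C=C1 | intermediate (not isolated)
19 | absinthin | CC1=C2[C@H]3OC(=O)[C@@H](C)[C@@H]3CC[C@](C)(O)[C@@H]2[C@H]2[C@@H]3[C@@H]4[C@@]([C@H]6OC(=O)[C@@H](C)[C@@H]6CC[C@]4(C)O)(C(C)=C3)[C@@H]12 | intermediate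
20 | absinthin 10'-perrhenate ester | CC1=C2[C@H]3OC(=O)[C@@H](C)[C@@H]3CC[C@](C)(O)[C@@H]2[C@H]2[C@@H]3[C@@H]4[C@@]([C@H]6OC(=O)[C@@H](C)[C@@H]6CC[C@]4(C)O[Re](=O)(=O)=O)(C(C)=C3)[C@@H]12 | intermediate (not isolated)
21 | anabsin 3'-O-dioxorhenium(V) alkoxide | CC1=C2[C@H]3OC(=O)[C@@H](C)[C@@H]3CC[C@](C)(O)[C@@H]2[C@H]2[C@@H]3[C@@H]4[C@]5([C@H]6OC(=O)[C@@H](C)[C@@H]6CC[C@]4(C)O[C@@]5(C)[C@H]3O[Re](=O)=O)[C@@H]12 | intermediate (not isolated)
22 | anabsin | CC1=C2[C@H]3OC(=O)[C@@H](C)[C@@H]3CC[C@](C)(O)[C@@H]2[C@H]2[C@@H]3[C@@H]4[C@]5([C@H]6OC(=O)[C@@H](C)[C@@H]6CC[C@]4(C)O[C@@]5(C)[C@H]3O)[C@@H]12 | target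

## Step count and risks
Total steps: 10. Longest linear sequence: 9 (steps 1–3 and 5–10; step 4 is a side branch).

**Step 5.** The risks are C7 versus C1 attack on the cross-conjugated trienone, the C11 ratio, and C6 versus C4 oxidation.
- The fallback sets out from 6 and comes back at 10, using known chemistry at the cost of three more steps.
- Chloranil in refluxing t-BuOH takes 6 only as far as the linear (4aR)-4,6-dien-3-one F1, which has no competing C1 acceptor site.
- Ketene acetal 9 under TiCl4 activation adds 1,6 to give the silyl dienol ether F2.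
- F2 is hydrolysed on work-up to the 3-oxoeudesm-4-en-12-oate F3.
- DDQ in neutral dioxane introduces the 1,2-double bond to give the 3-oxoeudesma-1,4-dien-12-oate F4.
- TMSOTf/Et3N removes the only vinylogously acidic proton of the ketone (H-6) to give 10, which is oxidised with mCPBA as in step 5.

**Step 9.** The risks are dehydration of the free tertiary alcohol to azulenogenic trienes, slow reaction, and isomeric dimers from other hydrogen-shift tautomers.
- The fallback sets out from 17 and comes back at 19.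
- N-(trimethylsilyl)imidazole converts 17 into artabsin trimethylsilyl ether F5.
- F5 tolerates heating as a concentrated toluene solution (70 °C) or 10 kbar pressure.
- It reacts through its 1αH-2,4-diene tautomer F6 to give absinthin bis(trimethylsilyl) ether F7.
- Citric acid in aqueous methanol releases 19.

**Step 10 (the proposed new step).** The risks are ionisation or elimination of the tertiary perrhenates and poor reach of the Re=O unit.
- The fallback sets out from 19 and comes back at 22, using known chemistry.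
- Hydroxyl-directed epoxidation with mCPBA/NaHCO3 (CH2Cl2, 0 °C) attacks the strained norbornene bond from the face of the C10'-OH to give absinthin exo-3',4'-epoxide F8.
- Catalytic camphorsulfonic acid (CH2Cl2, −20 °C) then opens F8 at the tertiary C4' in an SN1 sense.
- The only nucleophile in reach, C10'-OH, captures the cation from the exo face, so the ether and the exo 3'-OH of 22 result.

## Further compounds
F1 | step 5 | (4aR)-1,4a-dimethyl-4,4a,5,6-tetrahydronaphthalen-2(3H)-one (4,6-dien-3-one) | CC1=C2C=CCC[C@]2(C)CCC1=O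
F2 | step 5 | methyl (7R,10R,11S)-3-(trimethylsilyloxy)eudesma-3,5-dien-12-oate | CC1=C(O[Si](C)(C)C)CC[C@@]2(C)CC[C@@H]([C@H](C)C(=O)OC)C=C12
F3 | step 5 | methyl (7R,10R,11S)-3-oxoeudesm-4-en-12-oate | CC1=C2C[C@@H](CC[C@]2(C)CCC1=O)[C@H](C)C(=O)OC
F4 | step 5 | methyl (7R,10R,11S)-3-oxoeudesma-1,4-dien-12-oate | CC1=C2C[C@@H](CC[C@]2(C)C=CC1=O)[C@H](C)C(=O)OC
F5 | step 9 | artabsin trimethylsilyl ether | CC1=CCC2=C1[C@H]3OC(=O)[C@@H](C)[C@@H]3CC[C@]2(C)O[Si](C)(C)C
F6 | step 9 | trimethylsilyl ether of 18 (1αH-2,4-diene tautomer) | CC1=C2[C@H]3OC(=O)[C@@H](C)[C@@H]3CC[C@](C)(O[Si](C)(C)C)[C@@H]2C=C1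
F7 | step 9 | absinthin bis(trimethylsilyl) ether | CC1=C2[C@H]3OC(=O)[C@@H](C)[C@@H]3CC[C@](C)(O[Si](C)(C)C)[C@@H]2[C@H]2[C@@H]3[C@@H]4[C@@]([C@H]6OC(=O)[C@@H](C)[C@@H]6CC[C@]4(C)O[Si](C)(C)C)(C(C)=C3)[C@@H]12
F8 | step 10 | absinthin exo-3',4'-epoxide | CC1=C2[C@H]3OC(=O)[C@@H](C)[C@@H]3CC[C@](C)(O)[C@@H]2[C@H]2[C@@H]3[C@@H]4[C@@]([C@H]6OC(=O)[C@@H](C)[C@@H]6CC[C@]4(C)O)([C@@]7(C)O[C@H]73)[C@@H]12
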